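(The data are calculated on assumed constants, and the scatter is random.)

**Fraction left.** Compare flasks at the fraction of the charge not yet in the three products, never at the clock. The question is which set-up gives the highest share of target among target, isomer of the product A and isomer of the product B.

in all of them: catalyst 5 mol%

| flask | starting material | protic impurity | remark | time |
|---|---|---|---|---|
| red | 0.20 M | 0.010 M | run made earlier |  |
| green | 0.20 M | 0.0067 M | run made earlier |  |
| violet | 0.20 M | 0.015 M | run made earlier |  |
| ochre | 0.40 M | 0.010 M | run made earlier |  |
| west | 0.20 M (fed, over 20.0 min) | 0.0100 M | all but starting material at the start; starting material goes in evenly over 20.0 min, the run ends at 40 min | 40 min |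
| south | 0.20 M | 0.0100 M | a tube with plug flow, the mixed feed as stated, residence time 40 min | 40 min |
| south-east | 0.20 M | 0.0100 M | a single well-mixed tank run continuously and read at steady state, 40 min in it on average |  |
| east | 0.20 M | 0.0100 M | a closed flask charged with all of it at once and left for 40 min | 40 min |

- red (time / min: target / %, isomer of the product A / %, isomer of the product B / %): 2.00: 0, 0, 6; 4.00: 2, 0, 6; 10.0: 3, 0, 17; 25.0: 9, 3, 34
- green (time / min: target / %, isomer of the product A / %, isomer of the product B / %): 10.0: 8, 0, 19; 20.0: 8, 2, 32; 30.0: 8, 5, 40; 40.0: 12, 3, 44
- violet (time / min: target / %, isomer of the product A / %, isomer of the product B / %): 10.0: 2, 2, 20; 20.0: 6, 5, 28; 30.0: 10, 2, 35; 40.0: 11, 5, 47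
- ochre (time / min: target / %, isomer of the product A / %, isomer of the product B / %): 10.0: 6, 2, 32; 20.0: 9, 4, 47; 30.0: 13, 7, 52; 40.0: 15, 6, 55

(each reading ± 1.5 percentage points)

- the stated concentrations are those of everything mixed, before any reaction; amounts are the same in each set-up
- the feed brings no volume worth counting
- the earlier runs were made in a closed, stirred flask

- the set-up with the highest share of target in all that became target or isomer of the product A or isomer of the product B, at the outlet or at the end ("none" if the first two lie within 2 percentage points) (west / south / south-east / east / none)
- share of target in all that became target or isomer of the product A or isomer of the product B, at the outlet or at the end, west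
- share of target in all that became target or isomer of the product A or isomer of the product B, at the outlet or at the end, south
- share of target in all that became target or isomer of the product A or isomer of the product B, at the outlet or at the end, south-east
- share of target in all that became target or isomer of the product A or isomer of the product B, at the outlet or at the end, east

**First way.** The green and violet runs at 40.0 min leave 41.0% and 37.0% of the charge outside the products. I pool them, summing target and dividing by all three products. This gives the pooled target share (a selectivity) 18.9%.

**Second way.** The ochre run has twice the red charge and leaves 40.0% outside the products at 20.0 min. Its share there is 15.0%, so the two ways part.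

**Which cheats.** The ochre figure rests on one target reading, and one scatter on it shifts that share by 2.5 percentage points. The three ochre readings from 20.0 min on pool to 17.8%, though they span a falling fraction left. That is 1.1 points from the first way, less than the margin of 2 points. So the ochre run at 0.40 M reads within the margin of the green and violet runs at 0.20 M, though those two also differ from it in protic impurity. I commit to 18.9% for all four set-ups, with no winner.

**The forecast.** It says none: 18.5% for west (14% to 24%), 18.5% for south, 18% for south-east and 18.5% for east. My figure stands higher than its west value. Its ground: “Mixing pattern and feeding should therefore barely change selectivity”.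

**The flask.** West, south and east give 18.0%, 18.0% and 18.0%, and south-east gives 18.8%, so the answer is none: the gap of 0.80 points is smaller than the margin. West's share moves 5 points at 34 mol% of catalyst, against the 5 mol% charged. My share times west's products gives 9.50% target, and west holds 9.07%. The neighbour of west with 0.025 M of protic impurity puts 46.1% of the charge into products, so the share promises 8.70% target, and that neighbour holds 8.30%.

    isomer of the product A + catalyst ⇌ isomer of the product B + catalyst, rate k1*[catalyst]*[isomer of the product A] forward; the back reaction follows from the equilibrium constant (K = 4.50, k = 1.50 L mol⁻¹ min⁻¹)
    target ⇌ isomer of the product A (K = 0.500, k = 0.00810 min⁻¹)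
    isomer of the product B + catalyst ⇌ starting material + catalyst, rate k3*[catalyst]*[isomer of the product B] forward; the back reaction follows from the equilibrium constant (k = 0.650 L mol⁻¹ min⁻¹)
    starting material + catalyst ⇌ target + catalyst, rate k4*[starting material]*[catalyst] forward; the back reaction follows from the equilibrium constant (K = 1.60, k = 0.540 L mol⁻¹ min⁻¹)
    starting material + protic impurity → quenched substrate (k = 4.80 L mol⁻¹ min⁻¹)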